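**Strategy.** Everything rests on cutting the bond between C6 of ring A (the prenyl-bearing cyclohexene) and chain carbon C7. In the key step a palladium carbene coupling (Barluenga type) unites the N-tosylhydrazone of a 2,2,6-trimethyl-3-prenylcyclohexanone, in which C6 is still the carbonyl carbon and C5 an unresolved stereocentre, with an all-E C36 polyenyl iodide that already carries ring B. One operation forms C6–C7 and the tetrasubstituted C5=C6 double bond. It exploits the quaternary C1 of ring A: the palladium intermediate at C6 finds a β-hydrogen only on C5, so every C5 epimer converges. Two electrophilic carbons, a carbonyl carbon and an alkenyl iodide carbon, are joined by polarity reversal.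

Key step: step 15

**Remarks**
- Numbering: carotenoid locants are used for the target (ring A: C1 gem-dimethyl, C2 prenyl-bearing stereocentre, C5 methyl-bearing, C6 bonded to C7; chain C7–C15 and C15′–C7′; ring B primed). The target is (2R,2′S). Cyclohexanone intermediates use ketone locants (C1 = C=O = later C6; C2 = gem-dimethyl; C3 = stereocentre; C6 = CHMe = later C5).
- Ligand L is 1-mesityl-3-(1-hydroxy-4-methylpentan-2-yl)-4,5-dihydroimidazolium hexafluorophosphate, a leucinol-derived hydroxyalkyl N-heterocyclic carbene precursor available in both enantiomers. Assumption: (S)-L delivers the (3S)-ketone; if a test run shows the opposite sense, the two ligand enantiomers are exchanged between steps 1 and 8.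
- Assumption: crocetindialdehyde 20 (the C20 dialdehyde) and the Grignard solution 2 are purchased.
- The methyl-bearing C6 of the ketones is carried as an epimer mixture on purpose, because the coupling steps erase it.

**Ring B (2′S series)**

Step 1
Reactants: 1 2-methylcyclohex-2-en-1-one; 2 (1,3-dioxolan-2-ylmethyl)magnesium bromide
Product: 4 (3S)-3-(1,3-dioxolan-2-ylmethyl)-2,2-dimethylcyclohexan-1-one, via magnesium enolate 3 (not isolated)
Conditions: Cu(OTf)2 (3 mol %), (S)-L (4 mol %), Et2O, −10 °C, slow addition of 2 (THF solution); then MeI, DMPU, 0 °C → rt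
Reagents that add atoms: iodomethane, CI
Why: Copper-catalysed asymmetric conjugate addition of a Grignard reagent to an α-substituted cyclic enone, in which the chiral carbene–copper complex selects the face of C3 and so sets the (S) centre, followed by C-methylation of the regiodefined magnesium enolate at C2, which becomes the gem-dimethyl carbon.

Step 2
Reactants: 4 (3S)-3-(1,3-dioxolan-2-ylmethyl)-2,2-dimethylcyclohexan-1-one
Product: 6 (3S,6RS)-3-(1,3-dioxolan-2-ylmethyl)-2,2,6-trimethylcyclohexan-1-one, via lithium enolate 5 (not isolated)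
Conditions: LiN(iPr)2, THF, −78 °C; MeI, −78 → 0 °C
Reagents that add atoms: iodomethane, CI
Why: Kinetic enolate alkylation that can only occur at C6 because C2 is quaternary; the new C6 centre should form as an epimer mixture, which is acceptable since step 14 erases it.

Step 3
Reactants: 6 (3S,6RS)-3-(1,3-dioxolan-2-ylmethyl)-2,2,6-trimethylcyclohexan-1-one
Product: 7 2-[(1S,4RS)-2,2,4-trimethyl-3-oxocyclohexyl]acetaldehyde
Conditions: 1 M HCl, THF, 0 °C → rt
Reagents that add atoms: water, O
Why: Acid-catalysed hydrolysis of the dioxolane acetal, mild enough to leave the non-epimerisable C1 stereocentre and the hindered ketone untouched.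

Step 4
Reactants: 7 2-[(1S,4RS)-2,2,4-trimethyl-3-oxocyclohexyl]acetaldehyde
Product: 8 (3S,6RS)-2,2,6-trimethyl-3-(prop-2-en-1-yl)cyclohexan-1-one
Conditions: Ph3PCH3Br, KOtBu, THF, 0 °C; then 7, −78 °C → rt
Reagents that add atoms: methyltriphenylphosphonium bromide, C[P+](c1ccccc1)(c1ccccc1)c1ccccc1.[Br-]
Why: Wittig methylenation, chemoselective for the aldehyde because the ketone flanked by a quaternary and a tertiary carbon is too hindered to react with the ylide.

Step 5
Reactants: 9 2-methylidenepropane-1,3-diol
Product: 10 2-methylidenepropane-1,3-diyl bis(tert-butyldimethylsilyl) ether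
Conditions: TBSCl, imidazole, DMF, rt
Reagents that add atoms: tert-butyldimethylsilyl chloride, CC(C)(C)[Si](C)(C)Cl
Why: Standard imidazole-promoted silylation of two primary alcohols, giving a base-stable and fluoride-labile protecting group for the later palladium steps.

Step 6
Reactants: 8 (3S,6RS)-2,2,6-trimethyl-3-(prop-2-en-1-yl)cyclohexan-1-one; 10 2-methylidenepropane-1,3-diyl bis(tert-butyldimethylsilyl) ether
Product: 11 (3S,6RS)-3-[4-(tert-butyldimethylsilyloxy)-3-(tert-butyldimethylsilyloxymethyl)but-2-en-1-yl]-2,2,6-trimethylcyclohexan-1-one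
Conditions: second-generation Hoveyda–Grubbs catalyst RuCl2(H2IMes)(=CH–C6H4-2-OiPr) (5 mol %), 10 (4 equiv), CH2Cl2, 40 °C
Reagents that add atoms: none
Why: Olefin cross-metathesis of a terminal alkene with a 1,1-disubstituted alkene that does not homodimerise and is used in excess; the new trisubstituted alkene carries two identical CH2OTBS groups, so no E/Z question arises.

Step 7
Reactants: 11 (3S,6RS)-3-[4-(tert-butyldimethylsilyloxy)-3-(tert-butyldimethylsilyloxymethyl)but-2-en-1-yl]-2,2,6-trimethylcyclohexan-1-one
Product: 12 ring B N-tosylhydrazone (4-methylbenzenesulfonohydrazone of 11)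
Conditions: TsNHNH2, PPTS (cat.), 4 Å MS, THF, 60 °C
Reagents that add atoms: p-toluenesulfonohydrazide, Cc1ccc(cc1)S(=O)(=O)NN
Why: Acid-catalysed condensation of the hindered ketone with the sulfonohydrazide, run without alcohol solvent so that the silyl ethers should survive; hydrazone E/Z isomers are irrelevant for step 14.

**Ring A (2R series)**

Step 8
Reactants: 1 2-methylcyclohex-2-en-1-one; 2 (1,3-dioxolan-2-ylmethyl)magnesium bromide
Product: 14 (3R)-3-(1,3-dioxolan-2-ylmethyl)-2,2-dimethylcyclohexan-1-one, via magnesium enolate 13 (not isolated)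
Conditions: Cu(OTf)2 (3 mol %), (R)-L (4 mol %), Et2O, −10 °C, slow addition of 2 (THF solution); then MeI, DMPU, 0 °C → rt
Reagents that add atoms: iodomethane, CI
Why: The same copper-catalysed asymmetric conjugate addition and enolate methylation as step 1, with the enantiomeric ligand selecting the opposite face of C3 to set the (R) centre.

Step 9
Reactants: 14 (3R)-3-(1,3-dioxolan-2-ylmethyl)-2,2-dimethylcyclohexan-1-one
Product: 16 (3R,6RS)-3-(1,3-dioxolan-2-ylmethyl)-2,2,6-trimethylcyclohexan-1-one, via lithium enolate 15 (not isolated)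
Conditions: LiN(iPr)2, THF, −78 °C; MeI, −78 → 0 °C
Reagents that add atoms: iodomethane, CI
Why: Kinetic enolate alkylation at C6, the only enolisable position; the C6 epimer mixture is erased in step 15.

Step 10
Reactants: 16 (3R,6RS)-3-(1,3-dioxolan-2-ylmethyl)-2,2,6-trimethylcyclohexan-1-one
Product: 17 2-[(1R,4RS)-2,2,4-trimethyl-3-oxocyclohexyl]acetaldehyde
Conditions: 1 M HCl, THF, 0 °C → rt
Reagents that add atoms: water, O
Why: Acid-catalysed acetal hydrolysis that leaves the C1 stereocentre untouched.

Step 11
Reactants: 17 2-[(1R,4RS)-2,2,4-trimethyl-3-oxocyclohexyl]acetaldehyde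
Product: 18 (3R,6RS)-2,2,6-trimethyl-3-(3-methylbut-2-en-1-yl)cyclohexan-1-one
Conditions: iPrPPh3I, n-BuLi, THF, 0 °C; then 17, −78 °C → rt
Reagents that add atoms: isopropyltriphenylphosphonium iodide, CC(C)[P+](c1ccccc1)(c1ccccc1)c1ccccc1.[I-]
Why: Wittig olefination with the isopropylidene ylide, chemoselective for the aldehyde over the hindered ketone, which installs the prenyl group without any E/Z issue.

Step 12
Reactants: 18 (3R,6RS)-2,2,6-trimethyl-3-(3-methylbut-2-en-1-yl)cyclohexan-1-one
Product: 19 ring A N-tosylhydrazone (4-methylbenzenesulfonohydrazone of 18)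
Conditions: TsNHNH2, PPTS (cat.), EtOH, 70 °C
Reagents that add atoms: p-toluenesulfonohydrazide, Cc1ccc(cc1)S(=O)(=O)NN
Why: Acid-catalysed hydrazone condensation of the hindered ketone; the prenyl group tolerates the weak acid.

**Polyene and assembly**

Step 13
Reactants: 20 crocetindialdehyde
Product: 21 (all-E)-1,18-diiodo-3,7,12,16-tetramethyloctadeca-1,3,5,7,9,11,13,15,17-nonaene
Conditions: CrCl2 (16 equiv), CHI3 (6 equiv), THF/1,4-dioxane, 0 °C → rt, dark
Reagents that add atoms: iodoform, IC(I)I
Why: Twofold Takai olefination, in which the gem-dichromium reagent from iodoform and divalent chromium adds to each aldehyde and anti elimination should give the (E)-iodoalkenes that become C7=C8 and C7′=C8′.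

Step 14
Reactants: 12 ring B N-tosylhydrazone; 21 (all-E)-1,18-diiodo-3,7,12,16-tetramethyloctadeca-1,3,5,7,9,11,13,15,17-nonaene
Product: 23 ring B all-E nonaenyl iodide (iodine at C7; bis-TBS ether), via ring B diazoalkane 22 (not isolated)
Conditions: Pd2(dba)3 (2.5 mol %), XPhos (10 mol %), LiOtBu (2.5 equiv), 21 (3 equiv), 1,4-dioxane, 80 °C, Ar, dark
Reagents that add atoms: none
Why: Barluenga cross-coupling (diazoalkane from the hydrazone salt, palladium carbene at C6′, migratory insertion of the polyenyl group, β-hydride elimination from C5′–H as the only β-hydrogen) run with the diiodide in excess so that single coupling should dominate; the C5′ epimers of 12 converge and C2′ is untouched.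

Step 15
Reactants: 19 ring A N-tosylhydrazone; 23 ring B all-E nonaenyl iodide
Product: 25 bis(tert-butyldimethylsilyl) ether of the target, via ring A diazoalkane 24 (not isolated)
Conditions: Pd2(dba)3 (5 mol %), XPhos (20 mol %), LiOtBu (3 equiv), 19 (1.5 equiv), 1,4-dioxane, 80 °C, Ar, dark
Reagents that add atoms: none
Why: LiOtBu deprotonates 19, which loses lithium p-toluenesulfinate on warming to give the hindered diazoalkane 24 (Bamford–Stevens), while zerovalent palladium inserts into the C7–I bond of 23 with retention of the E geometry; the alkenyl divalent palladium iodide takes up 24 with loss of N2 to give a palladium carbene at C6, migratory insertion of the polyenyl group forms the C6–C7 bond, and syn β-hydride elimination gives the C5=C6 alkene and returns zerovalent palladium. The closest known reaction type is the Barluenga cross-coupling of ketone N-tosylhydrazones with alkenyl halides to give 1,3-dienes. No ring is closed and no stereocentre is created: the C5 stereocentre of 19 and its hydrazone E/Z isomerism are erased, so all isomers of 19 should converge on one product, while C2 and C2′ are remote spectators and C7=C8 keeps the geometry of the iodide. The regioselectivity the step needs is secured by the substrate, because the allylpalladium intermediate at C6 has a β-hydrogen only at C5 (C1 is quaternary, C7 is vinylic), and π–σ–π isomerisation lets palladium reach the face syn to C5–H in either C5 epimer. The chemoselectivity it needs (carbene transfer to palladium and not to the polyene or the prenyl double bond) rests on fast capture of the slowly released diazoalkane by the alkenylpalladium species, helped by the bulky electron-rich phosphine and the moderate temperature.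

Step 16
Reactants: 25 bis(tert-butyldimethylsilyl) ether of the target
Product: 26 target (2R,2′S)-diol CNP0213288.1
Conditions: TBAF (3 equiv), THF, 0 °C → rt, dark, Ar
Reagents that add atoms: none
Why: Fluoride-mediated cleavage of the two primary allylic silyl ethers, under which the polyene and both stereocentres should be unaffected.

**Compound list**

1 | 2-methylcyclohex-2-en-1-one | CC1=CCCCC1=O | starting material
2 | (1,3-dioxolan-2-ylmethyl)magnesium bromide | Br[Mg]CC1OCCO1 | starting material
3 | magnesium enolate of the (S) conjugate adduct | C(C1OCCO1)[C@@H]2CCCC(O[Mg]Br)=C2C | intermediate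
4 | (3S)-3-(1,3-dioxolan-2-ylmethyl)-2,2-dimethylcyclohexan-1-one | C(C1OCCO1)[C@@H]2CCCC(=O)C2(C)C | intermediate
5 | lithium enolate of 4 | C(C1OCCO1)[C@@H]2CCC=C(O[Li])C2(C)C | intermediate
6 | (3S,6RS)-3-(1,3-dioxolan-2-ylmethyl)-2,2,6-trimethylcyclohexan-1-one | C(C1OCCO1)[C@@H]2CCC(C)C(=O)C2(C)C | intermediate
7 | 2-[(1S,4RS)-2,2,4-trimethyl-3-oxocyclohexyl]acetaldehyde | O=CC[C@@H]1CCC(C)C(=O)C1(C)C | intermediate
8 | (3S,6RS)-2,2,6-trimethyl-3-(prop-2-en-1-yl)cyclohexan-1-one | C=CC[C@@H]1CCC(C)C(=O)C1(C)C | intermediate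
9 | 2-methylidenepropane-1,3-diol | C=C(CO)CO | starting material
10 | 2-methylidenepropane-1,3-diyl bis(tert-butyldimethylsilyl) ether | C=C(CO[Si](C)(C)C(C)(C)C)CO[Si](C)(C)C(C)(C)C | intermediate
11 | (3S,6RS)-3-[4-(tert-butyldimethylsilyloxy)-3-(tert-butyldimethylsilyloxymethyl)but-2-en-1-yl]-2,2,6-trimethylcyclohexan-1-one | CC(C)(C)[Si](C)(C)OCC(CO[Si](C)(C)C(C)(C)C)=CC[C@@H]1CCC(C)C(=O)C1(C)C | intermediate
12 | ring B N-tosylhydrazone (from 11) | CC(C)(C)[Si](C)(C)OCC(CO[Si](C)(C)C(C)(C)C)=CC[C@@H]1CCC(C)C(=NNS(=O)(=O)c2ccc(C)cc2)C1(C)C | intermediate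
13 | magnesium enolate of the (R) conjugate adduct | C(C1OCCO1)[C@H]2CCCC(O[Mg]Br)=C2C | intermediate
14 | (3R)-3-(1,3-dioxolan-2-ylmethyl)-2,2-dimethylcyclohexan-1-one | C(C1OCCO1)[C@H]2CCCC(=O)C2(C)C | intermediate
15 | lithium enolate of 14 | C(C1OCCO1)[C@H]2CCC=C(O[Li])C2(C)C | intermediate
16 | (3R,6RS)-3-(1,3-dioxolan-2-ylmethyl)-2,2,6-trimethylcyclohexan-1-one | C(C1OCCO1)[C@H]2CCC(C)C(=O)C2(C)C | intermediate
17 | 2-[(1R,4RS)-2,2,4-trimethyl-3-oxocyclohexyl]acetaldehyde | O=CC[C@H]1CCC(C)C(=O)C1(C)C | intermediate
18 | (3R,6RS)-2,2,6-trimethyl-3-(3-methylbut-2-en-1-yl)cyclohexan-1-one | CC(C)=CC[C@H]1CCC(C)C(=O)C1(C)C | intermediate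
19 | ring A N-tosylhydrazone (from 18) | CC(C)=CC[C@H]1CCC(C)C(=NNS(=O)(=O)c2ccc(C)cc2)C1(C)C | intermediate
20 | crocetindialdehyde, (all-E)-2,6,11,15-tetramethylhexadeca-2,4,6,8,10,12,14-heptaenedial | O=C/C(C)=C/C=C/C(C)=C/C=C/C=C(C)/C=C/C=C(C)/C=O | starting material
21 | (all-E)-1,18-diiodo-3,7,12,16-tetramethyloctadeca-1,3,5,7,9,11,13,15,17-nonaene | I/C=C/C(C)=C/C=C/C(C)=C/C=C/C=C(C)/C=C/C=C(C)/C=C/I | intermediate
22 | ring B diazoalkane (from 12) | CC(C)(C)[Si](C)(C)OCC(CO[Si](C)(C)C(C)(C)C)=CC[C@@H]1CCC(C)C(=[N+]=[N-])C1(C)C | intermediate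
23 | ring B all-E nonaenyl iodide: chain of 21 with iodine at C7 and the (5S)-5-[4-(TBSO)-3-(TBSO-methyl)but-2-enyl]-2,6,6-trimethylcyclohex-1-enyl ring at C7′ | I/C=C/C(C)=C/C=C/C(C)=C/C=C/C=C(C)/C=C/C=C(C)/C=C/C1=C(C)CC[C@@H](CC=C(CO[Si](C)(C)C(C)(C)C)CO[Si](C)(C)C(C)(C)C)C1(C)C | intermediate
24 | ring A diazoalkane (from 19) | CC(C)=CC[C@H]1CCC(C)C(=[N+]=[N-])C1(C)C | intermediate
25 | bis(tert-butyldimethylsilyl) ether of the target | CC(C)=CC[C@H]1CCC(C)=C(/C=C/C(C)=C/C=C/C(C)=C/C=C/C=C(C)/C=C/C=C(C)/C=C/C2=C(C)CC[C@@H](CC=C(CO[Si](C)(C)C(C)(C)C)CO[Si](C)(C)C(C)(C)C)C2(C)C)C1(C)C | intermediate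
26 | target, (2R,2′S)-2-(3-methylbut-2-enyl)-2′-[4-hydroxy-3-(hydroxymethyl)but-2-enyl]-β,β-carotene | CC(C)=CC[C@H]1CCC(C)=C(/C=C/C(C)=C/C=C/C(C)=C/C=C/C=C(C)/C=C/C=C(C)/C=C/C2=C(C)CC[C@@H](CC=C(CO)CO)C2(C)C)C1(C)C | target

**Totals and risks**

Total step count: 16. Longest linear sequence: 9 steps (1, 2, 3, 4, 6, 7, 14, 15, 16).

Step 15 (key coupling). The palladium carbene may form too slowly at the doubly flanked C6, so that the diazoalkane drains away by 1,2-hydride shift to the simple cyclohexene or by intramolecular reaction with the prenyl double bond. The nonaenyl iodide may also isomerise or degrade under the hot basic conditions. The fallback makes ring A the nucleophile by known chemistry; it sets out from ketone 18 and comes back at 25. Ketone 18 is condensed with 2,4,6-triisopropylbenzenesulfonohydrazide (cat. HCl, MeCN, rt) to the ring A trisylhydrazone F1. A Shapiro reaction (n-BuLi, TMEDA, THF, −78 → 0 °C), which can only deprotonate at the methyl-bearing α-carbon, is followed by trapping of the cyclohexenyllithium with 2-isopropoxy-4,4,5,5-tetramethyl-1,3,2-dioxaborolane to give the ring A cyclohexenyl pinacol boronate F2. Suzuki–Miyaura coupling of F2 with 23 (Pd(PPh3)4, aqueous TlOH, THF, rt, dark) should then give 25.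

Step 14 (single coupling of the diiodide). Coupling at both ends and loss of the excess diiodide to palladium-mediated decomposition may make the statistical differentiation of the two termini inefficient. The fallback differentiates the ends electronically and by protection; it sets out from 20 and comes back at 23. Takai olefination of 20, used in excess so that only one aldehyde reacts (the first olefination removes the acceptor that activates the second aldehyde), gives the iodo polyenal F3. Treatment with HC(OMe)3 and PPTS in MeOH gives the iodo polyenal dimethyl acetal F4. Barluenga coupling of F4 with 12 under the conditions of step 14 gives the ring B polyenal dimethyl acetal F5. Hydrolysis on wet silica gel with oxalic acid gives the ring B C35 polyenal F6, and a second Takai olefination returns to 23.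

Step 1 (and its mirror, step 8). The chelated, sluggish acetal Grignard reagent may add with poor facial selectivity or by competing 1,2-addition. The fallback replaces asymmetric catalysis by a racemic conjugate allylation and separation of enantiomers, both of which are needed because rings A and B have opposite configuration; it sets out from 1 and comes back at 8 and at 18. Copper-mediated conjugate allylation of 1 (allylmagnesium bromide, CuBr·SMe2, TMSCl, THF, −78 °C) gives the racemic silyl enol ether F7. MeLi and then MeI convert it into racemic 3-allyl-2,2-dimethylcyclohexanone F8. Preparative chromatography on a chiral stationary phase separates (3S)-3-allyl-2,2-dimethylcyclohexanone F9 from (3R)-3-allyl-2,2-dimethylcyclohexanone F10. F9 with LiN(iPr)2 and MeI gives 8. F10 under the same conditions gives (3R,6RS)-3-allyl-2,2,6-trimethylcyclohexanone F11, whose cross-metathesis with 2-methylbut-2-ene (second-generation Grubbs catalyst RuCl2(H2IMes)(PCy3)(=CHPh), CH2Cl2, 40 °C) returns to 18.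

**Further compounds**

F1 | step 15 | ring A trisylhydrazone (2,4,6-triisopropylbenzenesulfonohydrazone of 18) | CC(C)=CC[C@H]1CCC(C)C(=NNS(=O)(=O)c2c(C(C)C)cc(C(C)C)cc2C(C)C)C1(C)C
F2 | step 15 | ring A cyclohexenyl pinacol boronate, 2-[(5R)-2,6,6-trimethyl-5-(3-methylbut-2-en-1-yl)cyclohex-1-en-1-yl]-4,4,5,5-tetramethyl-1,3,2-dioxaborolane | CC(C)=CC[C@H]1CCC(C)=C(B2OC(C)(C)C(C)(C)O2)C1(C)C
F3 | step 14 | iodo polyenal, (all-E)-17-iodo-2,6,11,15-tetramethylheptadeca-2,4,6,8,10,12,14,16-octaenal | I/C=C/C(C)=C/C=C/C(C)=C/C=C/C=C(C)/C=C/C=C(C)/C=O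
F4 | step 14 | iodo polyenal dimethyl acetal | I/C=C/C(C)=C/C=C/C(C)=C/C=C/C=C(C)/C=C/C=C(C)/C(OC)OC
F5 | step 14 | ring B polyenal dimethyl acetal | COC(OC)/C(C)=C/C=C/C(C)=C/C=C/C=C(C)/C=C/C=C(C)/C=C/C1=C(C)CC[C@@H](CC=C(CO[Si](C)(C)C(C)(C)C)CO[Si](C)(C)C(C)(C)C)C1(C)C
F6 | step 14 | ring B C35 polyenal | O=C/C(C)=C/C=C/C(C)=C/C=C/C=C(C)/C=C/C=C(C)/C=C/C1=C(C)CC[C@@H](CC=C(CO[Si](C)(C)C(C)(C)C)CO[Si](C)(C)C(C)(C)C)C1(C)C
F7 | step 1 | racemic silyl enol ether, [(3-allyl-2-methylcyclohex-1-en-1-yl)oxy]trimethylsilane | C=CCC1CCCC(O[Si](C)(C)C)=C1C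
F8 | step 1 | racemic 3-allyl-2,2-dimethylcyclohexanone | C=CCC1CCCC(=O)C1(C)C
F9 | step 1 | (3S)-3-allyl-2,2-dimethylcyclohexanone | C=CC[C@@H]1CCCC(=O)C1(C)C
F10 | step 1 | (3R)-3-allyl-2,2-dimethylcyclohexanone | C=CC[C@H]1CCCC(=O)C1(C)C
F11 | step 1 | (3R,6RS)-3-allyl-2,2,6-trimethylcyclohexanone | C=CC[C@H]1CCC(C)C(=O)C1(C)C
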